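Labdane numbering is used throughout: ring A is C1–C5/C10, ring B is C5–C10, C11 and C12 are the chain methylenes on C9, C13=C14 is the chain alkene, C15 the acid carbon, C16 the acetoxymethyl carbon, C17 the methylene carbon on C8, C18/C19 the methyls on C4 and C20 the methyl on C10.

## Analysis of the target

The target 21 is a bicyclic ent-labdane: a trans-fused decalin (ring A with the C4 gem-dimethyl group, ring B) that carries a five-carbon chain on C9. All four stereocentres lie in ring B: C5 (R), C6 (R), C9 (R) and C10 (S). H5 is anti to the C20 methyl (trans fusion), the C9 chain is equatorial and on the same face as C20, and the C6 hydroxyl is equatorial, on the face of H5 and away from the two axial methyls (C20 and the axial methyl on C4). The exocyclic C8=C17 alkene is acid-sensitive and would move into conjugation with any carbonyl at C6. The chain ends in a (13Z)-enoic acid whose C16 acetoxymethyl group is cis to the carboxyl. This is the seco form of a butenolide, so loss of the acetyl group closes it to the lactone, and no basic hydrolysis is possible once the acetate is in place. The hard points are the quaternary C10 flanked by C9 and the crowded C4, the oxygen at C6 with the less accessible (equatorial) configuration, and the need for a single enantiomer with no obvious chiral-pool source. The strategy rests on ring B itself: oxygen at C6, an exocyclic alkene at C8, a carbon substituent at C9 and the C5–C10 bond shared with ring A. This is the pattern left when a 2-silyloxydiene spanning C7=C6–C5=C10 adds across the conjugated π-bond (C8=C9) of an allenic ester.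

## Retrosynthetic reasoning

21 from 20. The last operation only removes silicon-based groups: the silyl ether on O6 and the acetal-type ester on C15. Both fall to the same fluoride source under mildly acidic conditions that leave the allylic acetate, the free acid and both alkenes alone. Nothing basic is needed after the acetate is installed.

20 from 17. The C15–O16 acyl bond is notionally re-formed, so the Z geometry of C13=C14 is stored in a five-membered lactone and cannot be lost. In the forward sense hydroxide opens 17 to the carboxylate 18. The carboxylate is alkylated first (19) and only then is O16 acetylated. Acetylating 18 directly would pass through a mixed anhydride next to a free cis hydroxymethyl group, which would simply close back to 17.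

17 from 14 and 15. The C12–C13 sp3–sp2 bond is cut. This separates the whole stereochemical problem (14) from an achiral, purchasable heterocycle (15). The forward reaction is a Negishi coupling of the alkylzinc 16 derived from 14.

14 from 12. C12 is one carbon beyond what the cycloaddition delivers. The C12–I bond is traced to the terminal alkene C11=C12 of 12 by anti-Markovnikov hydrometalation and iodinolysis, which has to distinguish the monosubstituted alkene from the 1,1-disubstituted C8=C17.

12 from 11, 11 from 10, 10 from 9. The O6 silyl ether comes from the free equatorial alcohol 11. The C6–H bond of 11 comes from ketone 10 by an electron-transfer reduction that gives the more stable equatorial carbinol. The C5–H bond of 10 comes from protonation of the enol ether 9 on the face anti to C20. The enol ether is kept until this point so that it protects C6 during the redox changes at C11 and the ketone never coexists with an ester or aldehyde.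

9 from 8, 8 from 7, 7 from 6. The C11=C12 bond is cut (Wittig methylenation). Aldehyde 8 and alcohol 7 are oxidation-level adjustments of the ester carbon C11 that the cycloaddition installs.

6 from 4 and 5. This is the key disconnection: C7–C8 and C9–C10 are cut together. It removes ring B, both ring-B C–C stereocentres (C9, C10) and the exocyclic alkene in one step. It leads back to an achiral diene that already contains ring A and to an achiral, purchasable allenic ester. The forward reaction has to overcome the twist and crowding at C10 and control the absolute configuration there.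

4 from 3, 3 from 2, 2 from 1. The O–Si bond of 4 is formed by enol silylation of the methyl ketone 3. Ketone 3 comes from 1 by addition of a methyl nucleophile (2) and oxidation.

## Alternatives that were turned down

Alternative 1: Ring B is opened at C6–C7. The precursor A1 has ring A complete, a formyl group (C6) on C5 and, on C10, the C9 carbon bearing a benzyloxymethyl group (C11) and a 3-(trimethylsilyl)prop-1-en-2-yl group (C8, C7, C17).
- Forward step: a Lewis acid activates the aldehyde, the alkene terminus C7 attacks C6, silicon leaves from C17 and A2 results (intramolecular Hosomi–Sakurai reaction).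
- For it: the C6 carbinol and the C8=C17 alkene are created together and no β,γ-unsaturated ketone ever exists, so alkene migration is not an issue. A chair-like closure with the carbonyl oxygen equatorial should give the right C6 configuration. No enantioselective catalysis is needed once A1 is in hand. On these points it is stronger than the chosen route.
- Against it: A1 already contains C5, C9 and the quaternary C10, and the C9–C10 relationship would have to be set across an acyclic bond next to a quaternary centre. The hardest problem is moved upstream, not solved. The aldehyde sits between two quaternary carbons (C4 and C10), so it is slow to attack and can epimerize at C5. Reaching A1 would take many more steps than the three that give the diene 4.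
- Comparison: the chosen strategy makes C9, C10 and ring B in one early step from achiral pieces, so a failure shows at step four, not after a long precursor synthesis.

Alternative 2: Ring B is opened at C8–C9. The precursor A3 carries a silyl-protected carbinol (C6), a methylene (C7) and a 2-bromovinyl unit (C8, C17) on C5, and an (E)-enoate (C9=C11, C12 ester) on C10.
- Forward step: the vinyl radical at C8, generated with a tin or silane hydrogen donor, adds 6-exo-trig to C9 and the α-ester radical is reduced to give A4.
- For it: 6-exo vinyl-radical closures onto enoates are fast and tolerate crowding. The exocyclic alkene appears under neutral conditions. A4 already contains C12 at the ester level, which would remove the four-step C11-to-C12 homologation of the chosen route. On side-chain economy this alternative is clearly stronger.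
- Against it: C9 is created by attack on a trigonal carbon attached to quaternary C10, and nothing firm distinguishes chair-like from boat-like closure. Premature reduction of the vinyl radical or intramolecular hydrogen transfer competes. A3 again needs C5, C6 and the quaternary C10 with an alkenyl substituent in place, a long enantioselective preparation.
- Comparison: the chosen route is weaker late (homologation) but far shorter to the bicyclic core, and it sets C9 and C10 in the same event.

Alternative 3: The C5–C10 bond of ring A is cut. The precursor A5 is an (E)-configured ten-membered allylic lactone with a silyloxymethyl group on the carbinol carbon C11.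
- Forward step: the silyl ketene acetal of A5 rearranges through a chair-like [3,3] array spanned by the four-carbon tether (Ireland–Claisen ring contraction, geometrically like a germacrene-to-elemene Cope rearrangement). The C11–O bond is cleaved and ring A closes to the trans acid A6.
- For it: the rearrangement is suprafacial and stereospecific. It fixes quaternary C10 and C5, relative and absolute, by chirality transfer from one carbinol centre. On stereochemical reliability it is the strongest of the four approaches.
- Against it: it builds ring A, which compound 1 supplies for nothing. A5 is a medium-ring lactone with a trisubstituted E alkene and needs a difficult lactonization. The ketene acetal geometry inside the ring decides chair versus boat and therefore cis versus trans. Enolization at C5 beside the gem-dimethyl carbon is hindered. After the key step none of ring B exists: C7, C8 and C17 must be added, C8–C9 formed and C9 created from an sp2 carbon.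
- Comparison: the chosen strategy trades some stereochemical certainty for a much shorter and more convergent route.

Key step: step 4

Assumption: 15 is taken as purchasable, and the catalyst antipode written in step 4 is the one suggested by the usual ester-binding model; its mirror image would be used if the opposite sense of induction were found.

## Route

Step 1
Reactants: 1 β-cyclocitral (2,6,6-trimethylcyclohex-1-ene-1-carbaldehyde)
Product: 2 1-(2,6,6-trimethylcyclohex-1-en-1-yl)ethan-1-ol (racemic)
Conditions: MeMgBr, Et2O, 0 °C; H2O
Reagents that add atoms: methylmagnesium bromide, C[Mg]Br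
Why: Grignard 1,2-addition to the hindered, twisted enal; the new carbinol centre is removed in the next step, so its configuration does not matter.

Step 2
Reactants: 2 1-(2,6,6-trimethylcyclohex-1-en-1-yl)ethan-1-ol
Product: 3 1-(2,6,6-trimethylcyclohex-1-en-1-yl)ethan-1-one
Conditions: DMP (1,1,1-triacetoxy-1,1-dihydro-1,2-benziodoxol-3(1H)-one), CH2Cl2, rt
Reagents that add atoms: none
Why: Hypervalent-iodine oxidation of a secondary allylic alcohol to the ketone under neutral conditions that do not move the tetrasubstituted alkene.

Step 3
Reactants: 3 1-(2,6,6-trimethylcyclohex-1-en-1-yl)ethan-1-one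
Product: 4 tert-butyldimethyl{[1-(2,6,6-trimethylcyclohex-1-en-1-yl)ethenyl]oxy}silane
Conditions: t-BuMe2SiOTf, Et3N, CH2Cl2, 0 °C → rt
Reagents that add atoms: tert-butyldimethylsilyl trifluoromethanesulfonate, CC(C)(C)[Si](C)(C)OS(=O)(=O)C(F)(F)F
Why: Soft enolization and O-silylation of a methyl ketone; the only α-hydrogens are those of the methyl group, so the cross-conjugated 2-silyloxydiene forms.

Step 4
Reactants: 4 tert-butyldimethyl{[1-(2,6,6-trimethylcyclohex-1-en-1-yl)ethenyl]oxy}silane; 5 ethyl buta-2,3-dienoate
Product: 6 ethyl (9R,10S)-6-(tert-butyldimethylsilyloxy)-12,13,14,15,16-pentanor-ent-labda-5,8(17)-dien-11-oate, i.e. ethyl (1R,8aS)-4-(tert-butyldimethylsilyloxy)-5,5,8a-trimethyl-2-methylidene-1,2,3,5,6,7,8,8a-octahydronaphthalene-1-carboxylate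
Conditions: (S)-3,3-diphenyl-1-(o-tolyl)tetrahydro-1H,3H-pyrrolo[1,2-c][1,3,2]oxazaborole (20 mol%), HN(SO2CF3)2 (18 mol%), 4 Å sieves, CH2Cl2, −78 → 0 °C
Reagents that add atoms: none
Why: Proposed new method: the N-protonated oxazaborolidine binds the ester carbonyl of 5 and lowers the LUMO of its conjugated C8=C9 π-bond; the silyl enol ether terminus C7 of 4 (largest HOMO coefficient) bonds first to the central allene carbon C8 and the crowded C10 terminus then closes onto C9, a concerted but strongly asynchronous [4+2] cycloaddition that borders on a Mukaiyama–Michael addition followed by cation–enolate collapse; the closest known reaction types are oxazaborolidinium-catalysed Diels–Alder reactions of 2-silyloxydienes with acrylates, Lewis-acid-promoted cycloadditions of allenoates and thermal Diels–Alder reactions of 1,3,3-trimethyl-2-vinylcyclohexene-type dienes, none of which combines a chiral catalyst with a diene terminus this hindered. Ring B is closed by suprafacial six-membered [4+2] ring formation that makes C7–C8 and C9–C10 and leaves the orthogonal allene π-bond as the exocyclic C8=C17 alkene. C10 is set by the catalyst, which screens one face of the bound allenoate so that the diene adds to the other. C9 is set by exo placement of the ester, expected because an endo ester would lie under ring A against the C4 methyl on that face; exo puts C11 cis to the C20 methyl, the inside substituent of the diene. Regioselectivity comes from the donor at C6, site selectivity for the conjugated allene π-bond from its conjugation with the activated carbonyl, and the slim sp-hybridized dienophile is what allows the twisted s-cis diene to be reached. Should some endo adduct form, C9 can be converged at this stage by deprotonation to the ester dienolate and kinetic α-protonation anti to the C10 methyl.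

Step 5
Reactants: 6 ethyl (9R,10S)-6-(tert-butyldimethylsilyloxy)-12,13,14,15,16-pentanor-ent-labda-5,8(17)-dien-11-oate
Product: 7 (9R,10S)-6-(tert-butyldimethylsilyloxy)-12,13,14,15,16-pentanor-ent-labda-5,8(17)-dien-11-ol
Conditions: i-Bu2AlH (2.5 equiv), CH2Cl2, −78 → 0 °C; aq. potassium sodium tartrate
Reagents that add atoms: none
Why: Hydride reduction of the ester to the primary alcohol; the reagent is not basic, so C9 is not epimerized, and the silyl enol ether is inert to it.

Step 6
Reactants: 7 (9R,10S)-6-(tert-butyldimethylsilyloxy)-12,13,14,15,16-pentanor-ent-labda-5,8(17)-dien-11-ol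
Product: 8 (9R,10S)-6-(tert-butyldimethylsilyloxy)-12,13,14,15,16-pentanor-ent-labda-5,8(17)-dien-11-al
Conditions: DMP, pyridine, CH2Cl2, 0 °C; used without storage
Reagents that add atoms: none
Why: Buffered hypervalent-iodine oxidation; the neutral, cold conditions keep the β,γ-unsaturated aldehyde from epimerizing at C9 or conjugating, and spare the silyl enol ether.

Step 7
Reactants: 8 (9R,10S)-6-(tert-butyldimethylsilyloxy)-12,13,14,15,16-pentanor-ent-labda-5,8(17)-dien-11-al
Product: 9 (9R,10S)-6-(tert-butyldimethylsilyloxy)-13,14,15,16-tetranor-ent-labda-5,8(17),11-triene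
Conditions: Ph3PCH3Br, KN(SiMe3)2, THF, 0 °C; then 8, −78 → 0 °C
Reagents that add atoms: methylenetriphenylphosphorane (from methyltriphenylphosphonium bromide), C=P(c1ccccc1)(c1ccccc1)c1ccccc1
Why: Wittig methylenation; the unstabilized ylide adds to the aldehyde at −78 °C faster than it can deprotonate C9, and after this step C9 is no longer epimerizable.

Step 8
Reactants: 9 (9R,10S)-6-(tert-butyldimethylsilyloxy)-13,14,15,16-tetranor-ent-labda-5,8(17),11-triene
Product: 10 (5R,9R,10S)-13,14,15,16-tetranor-ent-labda-8(17),11-dien-6-one
Conditions: Bu4NF (1.1 equiv), AcOH (1.5 equiv), THF, −20 → 0 °C; crude ketone used at once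
Reagents that add atoms: none
Why: Fluoride cleaves the O–Si bond and the buffered enolate is protonated at C5 on the face anti to the axial C20 methyl (chair-like axial protonation), which sets C5 and the trans ring fusion; acetic acid keeps the medium from equilibrating the ketone toward its C6–C7 enol, the path by which C8=C17 would move into conjugation.

Step 9
Reactants: 10 (5R,9R,10S)-13,14,15,16-tetranor-ent-labda-8(17),11-dien-6-one
Product: 11 (5R,6R,9R,10S)-13,14,15,16-tetranor-ent-labda-8(17),11-dien-6-ol
Conditions: SmI2 (3 equiv), H2O, THF, 0 °C → rt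
Reagents that add atoms: none
Why: Electron-transfer reduction through a samarium ketyl (the type of a dissolving-metal ketone reduction); the bulky O–Sm group settles equatorial, away from the axial C20 and C4 methyls, so hydrogen arrives axially and C6 is set as the equatorial alcohol, where hydride reagents would attack from the open face and give the axial epimer. The isolated alkenes are not reduced and the reduction is fast enough to outrun alkene migration.

Step 10
Reactants: 11 (5R,6R,9R,10S)-13,14,15,16-tetranor-ent-labda-8(17),11-dien-6-ol
Product: 12 (5R,6R,9R,10S)-6-(triethylsilyloxy)-13,14,15,16-tetranor-ent-labda-8(17),11-diene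
Conditions: Et3SiOTf, 2,6-lutidine, CH2Cl2, −78 → 0 °C
Reagents that add atoms: triethylsilyl trifluoromethanesulfonate, CC[Si](CC)(CC)OS(=O)(=O)C(F)(F)F
Why: Silylation of the hindered secondary alcohol with the reactive triflate; the triethylsilyl ether protects O6 against the Zr–H and C–Zn reagents that follow and is easy to remove at the end.

Step 11
Reactants: 12 (5R,6R,9R,10S)-6-(triethylsilyloxy)-13,14,15,16-tetranor-ent-labda-8(17),11-diene
Product: 14 (5R,6R,9R,10S)-12-iodo-6-(triethylsilyloxy)-13,14,15,16-tetranor-ent-labd-8(17)-ene, via the C12 alkylzirconocene chloride 13 (not isolated)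
Conditions: Cp2Zr(H)Cl (1.5 equiv), THF, rt, dark; then I2 (1.1 equiv), 0 °C; aq. Na2S2O3
Reagents that add atoms: iodine, II
Why: Hydrozirconation puts zirconium on the terminal carbon C12 of the monosubstituted alkene, which reacts faster than the 1,1-disubstituted C8=C17 alkene; iodinolysis of the C–Zr bond gives the primary iodide.

Step 12
Reactants: 14 (5R,6R,9R,10S)-12-iodo-6-(triethylsilyloxy)-13,14,15,16-tetranor-ent-labd-8(17)-ene; 15 4-bromofuran-2(5H)-one
Product: 17 (5R,6R,9R,10S)-6-(triethylsilyloxy)-ent-labda-8(17),13-dien-15,16-olide, via the C12 alkylzinc iodide 16 (not isolated)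
Conditions: Zn dust (activated with BrCH2CH2Br and Me3SiCl), LiCl, THF, 40 °C; then 15, PdCl2(dppf) (5 mol%), THF, rt → 50 °C
Reagents that add atoms: none
Why: Zinc insertion into the primary C–I bond and Negishi coupling with the vinylogous acyl bromide; oxidative addition to the β-bromo-enoate is fast, the wide-bite-angle dppf ligand limits β-hydride elimination, and the alkylzinc is too weakly basic to attack the lactone or the silyl ether.

Step 13
Reactants: 17 (5R,6R,9R,10S)-6-(triethylsilyloxy)-ent-labda-8(17),13-dien-15,16-olide
Product: 20 [2-(trimethylsilyl)ethoxy]methyl (5R,6R,9R,10S,13Z)-16-acetoxy-6-(triethylsilyloxy)-ent-labda-8(17),13-dien-15-oate, via sodium hydroxy carboxylate 18 (not isolated), via hydroxy acetal ester 19 (not isolated)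
Conditions: NaOH (1.0 equiv), THF/H2O, 0 °C → rt; concentrate, dry (toluene); Me3SiCH2CH2OCH2Cl (1.05 equiv), DMF, 0 °C; then Ac2O, pyridine, DMAP (cat.), 0 °C
Reagents that add atoms: sodium hydroxide, [Na+].[OH-]; 2-(trimethylsilyl)ethoxymethyl chloride, C[Si](C)(C)CCOCCl; acetic anhydride, CC(=O)OC(C)=O
Why: Saponification opens the butenolide to carboxylate 18 with the Z geometry fixed by the ring; the carboxylate, the only anionic nucleophile present, is O-alkylated by the chloromethyl ether to 19, so that during DMAP-catalysed acetylation of the primary O16 hydroxyl there is no mixed anhydride next to the free alcohol to close the lactone again.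

Step 14
Reactants: 20 [2-(trimethylsilyl)ethoxy]methyl (5R,6R,9R,10S,13Z)-16-acetoxy-6-(triethylsilyloxy)-ent-labda-8(17),13-dien-15-oate
Product: 21 (5R,6R,9R,10S,13Z)-16-acetoxy-6-hydroxy-ent-labda-8(17),13-dien-15-oic acid (the target)
Conditions: aq. HF (5% in MeCN), 0 °C → rt; pH 4 buffer work-up
Reagents that add atoms: none
Why: Fluoride-assisted cleavage of the O6–Si bond and fragmentation of the 2-(trimethylsilyl)ethoxymethyl ester in one operation; dilute HF leaves the allylic acetate, the Z-enoic acid and the exocyclic alkene untouched.

## Compound list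

1 | β-cyclocitral (2,6,6-trimethylcyclohex-1-ene-1-carbaldehyde) | CC1=C(C=O)C(C)(C)CCC1 | starting material
2 | 1-(2,6,6-trimethylcyclohex-1-en-1-yl)ethan-1-ol (racemic) | CC(O)C1=C(C)CCCC1(C)C | intermediate
3 | 1-(2,6,6-trimethylcyclohex-1-en-1-yl)ethan-1-one | CC(=O)C1=C(C)CCCC1(C)C | intermediate
4 | tert-butyldimethyl{[1-(2,6,6-trimethylcyclohex-1-en-1-yl)ethenyl]oxy}silane | C=C(O[Si](C)(C)C(C)(C)C)C1=C(C)CCCC1(C)C | intermediate
5 | ethyl buta-2,3-dienoate | C=C=CC(=O)OCC | starting material
6 | ethyl (9R,10S)-6-(tert-butyldimethylsilyloxy)-12,13,14,15,16-pentanor-ent-labda-5,8(17)-dien-11-oate | C=C1CC(O[Si](C)(C)C(C)(C)C)=C2C(C)(C)CCC[C@@]2(C)[C@@H]1C(=O)OCC | intermediate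
7 | (9R,10S)-6-(tert-butyldimethylsilyloxy)-12,13,14,15,16-pentanor-ent-labda-5,8(17)-dien-11-ol | C=C1CC(O[Si](C)(C)C(C)(C)C)=C2C(C)(C)CCC[C@@]2(C)[C@@H]1CO | intermediate
8 | (9R,10S)-6-(tert-butyldimethylsilyloxy)-12,13,14,15,16-pentanor-ent-labda-5,8(17)-dien-11-al | C=C1CC(O[Si](C)(C)C(C)(C)C)=C2C(C)(C)CCC[C@@]2(C)[C@@H]1C=O | intermediate
9 | (9R,10S)-6-(tert-butyldimethylsilyloxy)-13,14,15,16-tetranor-ent-labda-5,8(17),11-triene | C=C1CC(O[Si](C)(C)C(C)(C)C)=C2C(C)(C)CCC[C@@]2(C)[C@@H]1C=C | intermediate
10 | (5R,9R,10S)-13,14,15,16-tetranor-ent-labda-8(17),11-dien-6-one | C=C1CC(=O)[C@@H]2C(C)(C)CCC[C@@]2(C)[C@@H]1C=C | intermediate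
11 | (5R,6R,9R,10S)-13,14,15,16-tetranor-ent-labda-8(17),11-dien-6-ol | C=C1C[C@@H](O)[C@@H]2C(C)(C)CCC[C@@]2(C)[C@@H]1C=C | intermediate
12 | (5R,6R,9R,10S)-6-(triethylsilyloxy)-13,14,15,16-tetranor-ent-labda-8(17),11-diene | C=C1C[C@@H](O[Si](CC)(CC)CC)[C@@H]2C(C)(C)CCC[C@@]2(C)[C@@H]1C=C | intermediate
13 | chlorobis(cyclopentadienyl)zirconium C12-alkyl derived from 12 (cyclopentadienyl rings drawn σ-bonded) | C=C1C[C@@H](O[Si](CC)(CC)CC)[C@@H]2C(C)(C)CCC[C@@]2(C)[C@@H]1CC[Zr](Cl)(C1C=CC=C1)C1C=CC=C1 | intermediate
14 | (5R,6R,9R,10S)-12-iodo-6-(triethylsilyloxy)-13,14,15,16-tetranor-ent-labd-8(17)-ene | C=C1C[C@@H](O[Si](CC)(CC)CC)[C@@H]2C(C)(C)CCC[C@@]2(C)[C@@H]1CCI | intermediate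
15 | 4-bromofuran-2(5H)-one | BrC1=CC(=O)OC1 | starting material
16 | C12 alkylzinc iodide derived from 14 | C=C1C[C@@H](O[Si](CC)(CC)CC)[C@@H]2C(C)(C)CCC[C@@]2(C)[C@@H]1CC[Zn]I | intermediate
17 | (5R,6R,9R,10S)-6-(triethylsilyloxy)-ent-labda-8(17),13-dien-15,16-olide | C=C1C[C@@H](O[Si](CC)(CC)CC)[C@@H]2C(C)(C)CCC[C@@]2(C)[C@@H]1CCC1=CC(=O)OC1 | intermediate
18 | sodium (5R,6R,9R,10S,13Z)-16-hydroxy-6-(triethylsilyloxy)-ent-labda-8(17),13-dien-15-oate | C=C1C[C@@H](O[Si](CC)(CC)CC)[C@@H]2C(C)(C)CCC[C@@]2(C)[C@@H]1CC/C(=C/C(=O)[O-])CO.[Na+] | intermediate
19 | [2-(trimethylsilyl)ethoxy]methyl (5R,6R,9R,10S,13Z)-16-hydroxy-6-(triethylsilyloxy)-ent-labda-8(17),13-dien-15-oate | C=C1C[C@@H](O[Si](CC)(CC)CC)[C@@H]2C(C)(C)CCC[C@@]2(C)[C@@H]1CC/C(=C/C(=O)OCOCC[Si](C)(C)C)CO | intermediate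
20 | [2-(trimethylsilyl)ethoxy]methyl (5R,6R,9R,10S,13Z)-16-acetoxy-6-(triethylsilyloxy)-ent-labda-8(17),13-dien-15-oate | C=C1C[C@@H](O[Si](CC)(CC)CC)[C@@H]2C(C)(C)CCC[C@@]2(C)[C@@H]1CC/C(=C/C(=O)OCOCC[Si](C)(C)C)COC(C)=O | intermediate
21 | (5R,6R,9R,10S,13Z)-16-acetoxy-6-hydroxy-ent-labda-8(17),13-dien-15-oic acid (CNP0182509.1) | C=C1C[C@@H](O)[C@@H]2C(C)(C)CCC[C@@]2(C)[C@@H]1CC/C(=C/C(=O)O)COC(C)=O | target

## Step count and risk

Total: 14 steps. Longest linear sequence: 14 steps, from 1 to 21; 5 and 15 enter as purchased partners.

Least certain steps: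

Step 4 (key step, proposed new method).
- What may go wrong: the bulky chiral Lewis acid may not turn over against the crowded, twisted C10 terminus. Proton or silyl transfer from the diene may generate an achiral silyl triflimide that drives a racemic background reaction. A stepwise pathway may close through the terminal allene carbon C17 in place of C9, or stop after conjugate addition. Endo approach of the ester would give the wrong relative configuration at C9. Facial discrimination at a quaternary diene terminus may be poor.
- Fallback (known chemistry), from 4 and 5 back to 7: the two partners are combined without catalyst at 12 kbar in CH2Cl2 (or neat at 120 °C), a thermal Diels–Alder reaction of an allenoate with a 2-silyloxydiene that is concerted and therefore uses the conjugated π-bond. The crude racemic adduct, whatever its composition at C9, is deprotonated with LiN(i-Pr)2 in THF at −78 °C to the racemic lithium dienolate F1 and protonated at −78 °C with AcOH to racemic 6 F2 (kinetic α-protonation anti to the C10 methyl). Reduction with i-Bu2AlH gives racemic 7 F3. Acylation with (1S)-camphanic chloride and pyridine gives two diastereomeric esters, which are separated by crystallization or chromatography. The (9R,10S) camphanate F4 is cleaved with K2CO3 in MeOH to 7, and the route continues at step 6.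

Step 13.
- What may go wrong: alkylation of the O16 hydroxyl alongside the carboxylate if any excess base is present, and re-closure of the hydroxy ester to the lactone (base-catalysed transesterification) before acetylation is complete. Re-closure returns 17, which can be recycled, but it can erode throughput.
- Fallback, from 17 back to 21: the lactone is opened with MeNHOMe·HCl and Me3Al in CH2Cl2 to the (13Z)-16-hydroxy N-methoxy-N-methyl amide F5, a much poorer internal acyl donor than any ester. Acetylation (Ac2O, pyridine) gives the acetoxy amide F6. Cp2Zr(H)Cl reduces the amide to the (13Z)-16-acetoxy enal F7, and Pinnick oxidation (NaClO2, NaH2PO4, 2-methylbut-2-ene) gives the (13Z)-16-acetoxy-6-(triethylsilyloxy) acid F8. HF·pyridine in THF then removes the silyl ether to give 21.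

Step 11.
- What may go wrong: competing hydrozirconation of the exocyclic C8=C17 alkene, slow addition to the vinyl group (it is attached to a tertiary carbon next to quaternary C10), and addition of iodine to an alkene during the quench.
- Fallback, from 12 back to 14: rhodium-catalysed hydroboration with pinacolborane and RhCl(PPh3)3 in THF, which strongly prefers monosubstituted alkenes, gives the C12 pinacol boronate F9. Oxidation with NaBO3 in THF/H2O gives the C12 alcohol F10, and an Appel reaction (I2, PPh3, imidazole) gives 14.

Step 8.
- What may go wrong: migration of the C8=C17 double bond into conjugation with the new C6 carbonyl through the C6–C7 enol, during cleavage or on handling of the ketone, and some protonation of C5 from the face of the C20 methyl (cis fusion).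
- Fallback, from 9 back to 11: the ketone is not allowed to accumulate. Bu4NF in THF at −20 °C, without acid, converts 9 into the tetrabutylammonium enolate F11, and this solution is added to SmI2/H2O in THF at 0 °C. Water protonates C5 and the nascent ketone 10 is reduced at once to 11, so that no enolizable β,γ-unsaturated ketone is ever handled.

## Further compounds

F1 | step 4 | racemic lithium ester dienolate of the cycloadduct (C9 trigonal) | C=C1CC(O[Si](C)(C)C(C)(C)C)=C2C(C)(C)CCC[C@@]2(C)C1=C([O-])OCC.[Li+].C=C1CC(O[Si](C)(C)C(C)(C)C)=C2C(C)(C)CCC[C@]2(C)C1=C([O-])OCC.[Li+]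
F2 | step 4 | racemic 6 (6 and its enantiomer) | C=C1CC(O[Si](C)(C)C(C)(C)C)=C2C(C)(C)CCC[C@@]2(C)[C@@H]1C(=O)OCC.C=C1CC(O[Si](C)(C)C(C)(C)C)=C2C(C)(C)CCC[C@]2(C)[C@H]1C(=O)OCC
F3 | step 4 | racemic 7 (7 and its enantiomer) | C=C1CC(O[Si](C)(C)C(C)(C)C)=C2C(C)(C)CCC[C@@]2(C)[C@@H]1CO.C=C1CC(O[Si](C)(C)C(C)(C)C)=C2C(C)(C)CCC[C@]2(C)[C@H]1CO
F4 | step 4 | (1S,4R)-camphanate ester of 7 | C=C1CC(O[Si](C)(C)C(C)(C)C)=C2C(C)(C)CCC[C@@]2(C)[C@@H]1COC(=O)[C@@]12CC[C@@](C)(C(=O)O1)C2(C)C
F5 | step 13 | (5R,6R,9R,10S,13Z)-16-hydroxy-N-methoxy-N-methyl-6-(triethylsilyloxy)-ent-labda-8(17),13-dien-15-amide | C=C1C[C@@H](O[Si](CC)(CC)CC)[C@@H]2C(C)(C)CCC[C@@]2(C)[C@@H]1CC/C(=C/C(=O)N(C)OC)CO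
F6 | step 13 | (5R,6R,9R,10S,13Z)-16-acetoxy-N-methoxy-N-methyl-6-(triethylsilyloxy)-ent-labda-8(17),13-dien-15-amide | C=C1C[C@@H](O[Si](CC)(CC)CC)[C@@H]2C(C)(C)CCC[C@@]2(C)[C@@H]1CC/C(=C/C(=O)N(C)OC)COC(C)=O
F7 | step 13 | (5R,6R,9R,10S,13Z)-16-acetoxy-6-(triethylsilyloxy)-ent-labda-8(17),13-dien-15-al | C=C1C[C@@H](O[Si](CC)(CC)CC)[C@@H]2C(C)(C)CCC[C@@]2(C)[C@@H]1CC/C(=C/C=O)COC(C)=O
F8 | step 13 | (5R,6R,9R,10S,13Z)-16-acetoxy-6-(triethylsilyloxy)-ent-labda-8(17),13-dien-15-oic acid | C=C1C[C@@H](O[Si](CC)(CC)CC)[C@@H]2C(C)(C)CCC[C@@]2(C)[C@@H]1CC/C(=C/C(=O)O)COC(C)=O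
F9 | step 11 | C12 pinacol boronate of 12 | C=C1C[C@@H](O[Si](CC)(CC)CC)[C@@H]2C(C)(C)CCC[C@@]2(C)[C@@H]1CCB1OC(C)(C)C(C)(C)O1
F10 | step 11 | (5R,6R,9R,10S)-6-(triethylsilyloxy)-13,14,15,16-tetranor-ent-labd-8(17)-en-12-ol | C=C1C[C@@H](O[Si](CC)(CC)CC)[C@@H]2C(C)(C)CCC[C@@]2(C)[C@@H]1CCO
F11 | step 8 | tetrabutylammonium C5–C6 enolate of 10 | C=C1CC([O-])=C2C(C)(C)CCC[C@@]2(C)[C@@H]1C=C.CCCC[N+](CCCC)(CCCC)CCCC
A1 | alternative 1 | 11-benzyloxy-17-(trimethylsilyl)-6,7-seco-ent-drim-7-en-6-al (ring-A aldehyde with the 3-(trimethylsilyl)prop-1-en-2-yl group on C9) | O=C[C@@H]1C(C)(C)CCC[C@@]1(C)[C@H](COCc1ccccc1)C(=C)C[Si](C)(C)C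
A2 | alternative 1 | 11-O-benzyl-6-hydroxy-ent-albicanol | C=C1C[C@@H](O)[C@@H]2C(C)(C)CCC[C@@]2(C)[C@@H]1COCc1ccccc1
A3 | alternative 2 | 8,9-seco precursor: ring A with CH(OSiMe2t-Bu)CH2C(Br)=CH2 on C5 and the methyl (E)-propenoate on C10 | C=C(Br)C[C@@H](O[Si](C)(C)C(C)(C)C)[C@@H]1C(C)(C)CCC[C@@]1(C)/C=C/C(=O)OC
A4 | alternative 2 | methyl 6-(tert-butyldimethylsilyloxy)-ent-albican-12-oate (C11 methylene, C12 ester) | C=C1C[C@@H](O[Si](C)(C)C(C)(C)C)[C@@H]2C(C)(C)CCC[C@@]2(C)[C@@H]1CC(=O)OC
A5 | alternative 3 | (E)-ten-membered allylic lactone, (S) at the carbinol carbon C11, bearing CH2OSiMe2t-Bu | O=C1CC(C)(C)CCC/C(C)=C/[C@@H](CO[Si](C)(C)C(C)(C)C)O1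
A6 | alternative 3 | (1R,2S)-2-[(E)-3-(tert-butyldimethylsilyloxy)prop-1-enyl]-2,6,6-trimethylcyclohexane-1-carboxylic acid | OC(=O)[C@@H]1C(C)(C)CCC[C@@]1(C)/C=C/CO[Si](C)(C)C(C)(C)C
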